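**Retrosynthetic overview**

1. The target comes from a Tsuji–Wacker oxidation of a spiro cyclopent-2-en-1-ol, which is made last by an iridium-catalysed [3+2] annulation of an exocyclic 1,3-diene with a (Z)-β-boryl acrolein (forms the ring CH2–C bond and the spiro C–CH(OH) bond).
2. Enabling feature: the carbinol CH of the cyclopentanone is bonded to the spiro carbon, which is also a cyclohexene ring member allylic to the ring C=C and carries the CH2 alpha to the ketone. O–CH–C(spiro)–C=C is a homoallylic-alcohol retron, so spiro C, its CH2 and the ring C=C unravel to an exocyclic-methylene diene.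
3. The diene comes from an α-substituted cyclohexenone (Lombardo methylenation; tertiary carbinol by oxidation and MeMgBr), and this from an allylic alcohol obtained by acid translactonisation of a bridged 2-oxabicyclo[2.2.2]octenone to the cyclopentane-fused γ-lactone.
4. The bridged lactone comes from the Diels–Alder adduct of 3,5-dibromo-2-pyrone and (R)-4-silyloxycyclopentenone (sets both ring-fusion CH, the trans lactone α-CH and oxygen on the future spiro carbon). The side chain is added by Heck coupling and Rh/(R)-BINAP 1,4-addition of isopropenyl.
5. Ring order: cyclopentane (chiral building block), then cyclohexene with bridged lactone (step 1), then γ-lactone (step 6), then spiro cyclopentane (step 13).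

Key step: step 13

Remark: the lactone α-CH (allylic, trans ring fusion) is assumed to be base-labile, so every step after the bridged lactone is opened is run under neutral or acidic conditions.

**Route**

Step 1
Reactants: 1 3,5-dibromo-2H-pyran-2-one; 2 (R)-4-(tert-butyldimethylsilyloxy)cyclopent-2-en-1-one
Product: 3 endo dibromo bridged lactone (4,7-dibromo-2-oxabicyclo[2.2.2]oct-7-en-3-one cis-fused at C5–C6 to a 3-silyloxycyclopentanone)
Conditions: toluene, 100 °C, sealed tube
Reagents that add atoms: none
Why: Diels–Alder reaction of the ambiphilic dibromopyrone, in which the enone α-carbon should bond to the brominated C3 as with acrylates and vinyl ketones; endo approach anti to the OTBS group sets both ring-fusion CH centres and holds the lactone carbonyl trans to the cyclopentanone carbon, as the target's lactone requires.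

Step 2
Reactants: 3 endo dibromo bridged lactone
Product: 4 monobromo bridged lactone (bridgehead C–H, alkenyl bromide kept)
Conditions: Bu3SnH (1.05 equiv), AIBN (cat.), benzene, 80 °C
Reagents that add atoms: none
Why: Radical reductive dehalogenation removes the weak tertiary α-carbonyl C–Br bond selectively over the alkenyl C–Br bond; the bridgehead carbon cannot invert.

Step 3
Reactants: 4 monobromo bridged lactone
Product: 5 bridged lactone cyclopentanol
Conditions: NaBH4, MeOH/CH2Cl2, −78 °C
Reagents that add atoms: none
Why: Chemoselective ketone reduction; hydride attacks the convex face of the cyclopentanone (away from the bicyclooctene), so the hydroxyl ends cis to the ring-fusion C–C bonds, as the later lactone needs.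

Step 4
Reactants: 5 bridged lactone cyclopentanol; 6 methyl acrylate
Product: 7 (E)-dienoate bridged lactone
Conditions: Pd(OAc)2 (5 mol %), P(o-tol)3, Et3N, MeCN, 70 °C
Reagents that add atoms: none
Why: Mizoroki–Heck coupling of the alkenyl bromide; syn insertion and syn β-hydride elimination give the (E)-enoate.

Step 5
Reactants: 7 (E)-dienoate bridged lactone; 8 isopropenylboronic acid pinacol ester
Product: 9 bridged lactone with complete side chain (side-chain CH of S configuration)
Conditions: [Rh(OH)((R)-binap)]2 (3 mol % Rh), dioxane/H2O 10:1, 60 °C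
Reagents that add atoms: none
Why: Hayashi–Miyaura rhodium-catalysed asymmetric 1,4-addition of an alkenylboronate; by the established facial model (R)-BINAP delivers the alkenyl group to the α-re face and sets the S centre under catalyst control, and 1,6-addition is disfavoured at the hindered δ-carbon next to the bridgehead.

Step 6
Reactants: 9 bridged lactone with complete side chain
Product: 12 diol γ-lactone, via ring-opened methyl ester 10 (not isolated), via silylated γ-lactone 11 (not isolated)
Conditions: CSA (0.3 equiv), MeOH, rt
Reagents that add atoms: none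
Why: Acid-catalysed transesterification opens the strained bridged lactone to the methyl ester, whose γ-hydroxyl should reclose to the less strained cyclopentane-fused γ-lactone (translactonisation), and the same acid solvolyses the secondary silyl ether; no stereocentre is touched.

Step 7
Reactants: 12 diol γ-lactone
Product: 13 α-substituted cyclohexenone γ-lactone
Conditions: MnO2 (activated, excess), CH2Cl2, rt
Reagents that add atoms: none
Why: Chemoselective MnO2 oxidation of the allylic alcohol only; the non-allylic cyclopentanol is left alone.

Step 8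
Reactants: 13 α-substituted cyclohexenone γ-lactone
Product: 14 exocyclic diene cyclopentanol
Conditions: Zn, CH2Br2, TiCl4 (Lombardo reagent), THF/CH2Cl2, 0 °C to rt
Reagents that add atoms: dibromomethane, BrCBr
Why: Takai–Lombardo methylenation converts the ketone to the exocyclic methylene under non-basic conditions, sparing lactone, ester and the acidic γ-CH of the enone.

Step 9
Reactants: 14 exocyclic diene cyclopentanol
Product: 15 exocyclic diene cyclopentanone
Conditions: Dess–Martin periodinane, NaHCO3, CH2Cl2, 0 °C
Reagents that add atoms: none
Why: Dess–Martin oxidation of the only remaining secondary alcohol under buffered conditions, which avoids β-elimination of the lactone oxygen.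

Step 10
Reactants: 15 exocyclic diene cyclopentanone
Product: 16 exocyclic diene tertiary alcohol
Conditions: MeMgBr, CeCl3 (anhydrous), THF, −78 °C; aq. NH4Cl
Reagents that add atoms: methylmagnesium bromide, C[Mg]Br
Why: Organocerium 1,2-addition, which outpaces enolisation and β-elimination; methyl should enter from the convex face of the cyclopentanone (opposite the lactone and cyclohexene rings), giving the hydroxyl cis to the lactone oxygen.

Step 11
Reactants: 17 3,3-diethoxyprop-1-yne
Product: 18 (Z)-alkenylboronate diethyl acetal
Conditions: HBpin, [Rh(cod)Cl]2 (1.5 mol %), P(i-Pr)3, Et3N, cyclohexane, rt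
Reagents that add atoms: pinacolborane, [H]B1OC(C)(C)C(C)(C)O1
Why: Rhodium-catalysed trans-hydroboration of a terminal alkyne (via a rhodium vinylidene) gives the (Z)-1-alkenylboronate.

Step 12
Reactants: 18 (Z)-alkenylboronate diethyl acetal
Product: 19 (Z)-3-(pinacolboryl)acrylaldehyde
Conditions: PPTS (cat.), acetone/H2O 10:1, 0 °C to rt; used at once
Reagents that add atoms: water, O
Why: Mild acid-catalysed acetal hydrolysis unmasks the aldehyde; short contact time should keep the Z geometry.

Step 13
Reactants: 16 exocyclic diene tertiary alcohol; 19 (Z)-3-(pinacolboryl)acrylaldehyde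
Product: 20 spiro cyclopent-2-en-1-ol
Conditions: [Ir(OH)(cod)]2 (5 mol % Ir), toluene/H2O 20:1, 60 °C, slow addition of 19 (1.5 equiv)
Reagents that add atoms: none
Why: Proposed new method: the alkenyl group passes from boron to Ir(I), the alkenyl–Ir bond adds across the exocyclic C=CH2 with carbon going to the terminal CH2, and the resulting π-allyl–Ir (spiro carbon and ring C=C) adds through its more substituted terminus to the tethered cis-aldehyde before water protonates the iridium alkoxide and regenerates Ir–OH. The closest known reaction type is the Ir- or Rh-catalysed [3+2] annulation of 1,3-dienes with 2-formylarylboronic acids to 2-vinylindan-1-ols, here extended to a β-formyl alkenylboronate and to a 2-substituted exocyclic diene so that a spiro quaternary carbon results. The cyclopentene ring closes by 5-exo-trig attack of the allyl terminus on the aldehyde carbon through a six-membered Ir–C–C=C···C=O transition state. The spiro centre is set by substrate control, iridium and hence the new C–C bond staying on the diene face opposite the cis-fused cyclopentane carbon on the neighbouring ring-fusion carbon, and the carbinol centre by the closed transition state, which holds the alkoxide oxygen syn to the ring alkene carbon. The step needs insertion at the exocyclic methylene rather than at the trisubstituted ring alkene or the isopropenyl group, which the conjugated diene and its unhindered CH2 terminus should secure, and ring closure faster than protonation of the allyl–Ir, which the Z geometry of 19 secures; base-free hydroxo-iridium conditions protect the lactone α-CH.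

Step 14
Reactants: 20 spiro cyclopent-2-en-1-ol
Product: 21 CNP0255095.1 (target)
Conditions: PdCl2 (10 mol %), CuCl (1 equiv), O2 (1 atm), DMF/H2O 7:1, rt
Reagents that add atoms: water, O
Why: Tsuji–Wacker oxidation; water should attack the alkene carbon remote from the electron-withdrawing allylic hydroxyl, so the ketone forms next to the ring CH2 (β-hydroxy ketone), while the 1,1-disubstituted and trisubstituted alkenes are unreactive under these conditions.

**Compound list**

1 | 3,5-dibromo-2H-pyran-2-one | O=C1OC=C(Br)C=C1Br | starting material
2 | (R)-4-(tert-butyldimethylsilyloxy)cyclopent-2-en-1-one | O=C1C=C[C@H](O[Si](C)(C)C(C)(C)C)C1 | starting material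
3 | endo adduct: 4,7-dibromo-2-oxabicyclo[2.2.2]oct-7-en-3-one cis-fused at C5–C6 to a cyclopentanone (C=O carbon on C5, TBSO carbon on C6, five-membered ring on the alkene-bridge side, OTBS anti to the bicycle) | BrC1=C[C@@]2(Br)C(=O)O[C@@H]1[C@@H]3[C@H]2C(=O)C[C@H]3O[Si](C)(C)C(C)(C)C | intermediate
4 | 4-debromo analogue of 3 (bridgehead C4–H, 7-bromoalkene kept) | BrC1=C[C@H]2C(=O)O[C@@H]1[C@@H]3[C@H]2C(=O)C[C@H]3O[Si](C)(C)C(C)(C)C | intermediate
5 | alcohol of 4: cyclopentanol OH on the concave face, cis to the ring-fusion C–C bonds, trans to OTBS | BrC1=C[C@H]2C(=O)O[C@@H]1[C@@H]3[C@H]2[C@H](O)C[C@H]3O[Si](C)(C)C(C)(C)C | intermediate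
6 | methyl acrylate | C=CC(=O)OC | starting material
7 | 5 with the 7-bromine replaced by (E)-CH=CH–CO2Me | COC(=O)/C=C/C1=C[C@H]2C(=O)O[C@@H]1[C@@H]3[C@H]2[C@H](O)C[C@H]3O[Si](C)(C)C(C)(C)C | intermediate
8 | isopropenylboronic acid pinacol ester | CC(=C)B1OC(C)(C)C(C)(C)O1 | starting material
9 | 7 after 1,4-addition of isopropenyl: C7 bears (S)-CH(isopropenyl)CH2CO2Me | C=C(C)[C@H](CC(=O)OC)C1=C[C@H]2C(=O)O[C@@H]1[C@@H]3[C@H]2[C@H](O)C[C@H]3O[Si](C)(C)C(C)(C)C | intermediate
10 | ring-opened methyl ester: cyclohexene with CO2Me and allylic OH cis-1,4, cis-fused cyclopentane carrying OH (cis to the ring fusion bonds) and OTBS | C=C(C)[C@H](CC(=O)OC)C1=C[C@@H](C(=O)OC)[C@@H]2[C@H](O)C[C@@H](O[Si](C)(C)C(C)(C)C)[C@@H]2[C@H]1O | intermediate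
11 | tricyclic γ-lactone (trans-fused to cyclohexene, cis-fused to cyclopentane) with allylic OH and OTBS | C=C(C)[C@H](CC(=O)OC)C1=C[C@H]2C(=O)O[C@@H]3C[C@@H](O[Si](C)(C)C(C)(C)C)[C@@H]([C@@H]32)[C@H]1O | intermediate
12 | diol γ-lactone: 11 without the silyl group | C=C(C)[C@H](CC(=O)OC)C1=C[C@H]2C(=O)O[C@@H]3C[C@@H](O)[C@@H]([C@@H]32)[C@H]1O | intermediate
13 | cyclohexenone γ-lactone: allylic alcohol of 12 oxidised to the ketone | C=C(C)[C@H](CC(=O)OC)C1=C[C@H]2C(=O)O[C@@H]3C[C@@H](O)[C@@H]([C@@H]32)C1=O | intermediate
14 | exocyclic diene: ketone of 13 replaced by C=CH2 | C=C(C)[C@H](CC(=O)OC)C1=C[C@H]2C(=O)O[C@@H]3C[C@@H](O)[C@@H]([C@@H]32)C1=C | intermediate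
15 | diene ketone: cyclopentanol of 14 oxidised | C=C(C)[C@H](CC(=O)OC)C1=C[C@H]2C(=O)O[C@@H]3CC(=O)[C@@H]([C@@H]32)C1=C | intermediate
16 | diene tertiary alcohol: C(CH3)(OH) with OH cis to the lactone oxygen, methyl cis to the ring-fusion hydrogens | C=C(C)[C@H](CC(=O)OC)C1=C[C@H]2C(=O)O[C@@H]3C[C@](C)(O)[C@@H]([C@@H]32)C1=C | intermediate
17 | 3,3-diethoxyprop-1-yne | C#CC(OCC)OCC | starting material
18 | (Z)-2-(3,3-diethoxyprop-1-en-1-yl)-4,4,5,5-tetramethyl-1,3,2-dioxaborolane | CCOC(OCC)/C=C\B1OC(C)(C)C(C)(C)O1 | intermediate
19 | (Z)-3-(4,4,5,5-tetramethyl-1,3,2-dioxaborolan-2-yl)acrylaldehyde | O=C/C=C\B1OC(C)(C)C(C)(C)O1 | intermediate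
20 | spiro cyclopent-2-en-1-ol: carbinol carbon on the face of the ring-fusion hydrogen, OH syn to the cyclohexene alkene carbon | C=C(C)[C@H](CC(=O)OC)C1=C[C@H]2C(=O)O[C@@H]3C[C@](C)(O)[C@@H]([C@@H]32)[C@]12CC=C[C@@H]2O | intermediate
21 | CNP0255095.1 | C=C(C)[C@H](CC(=O)OC)C1=C[C@H]2C(=O)O[C@@H]3C[C@](C)(O)[C@@H]([C@@H]32)[C@]12CC(=O)C[C@@H]2O | target

**Step count and risks**

Total step count: 14. Longest linear sequence: 12 steps (steps 1–10, 13, 14); steps 11–12 prepare the annulation reagent.

Step 13 (proposed new method). What may go wrong: the alkenyl–iridium species may add to the enal of a second reagent molecule, or the allyl–iridium may be protonated before it reaches the aldehyde, so that no ring forms. The fallback sets out from 16 and uses known chemistry in two stages. A copper-catalysed borylative three-component coupling of the diene with bis(pinacolato)diboron and (Z)-3-iodoacrolein (O=C/C=C\I; CuCl, PCy3, NaOt-Bu cat., THF, then MeOH) should place Bpin on the exocyclic CH2 and add the allyl-copper through the ring carbon to the aldehyde, giving the boryl iodoalkenyl homoallylic alcohol F1. An intramolecular B-alkyl Suzuki–Miyaura coupling (PdCl2(dppf), K3PO4, DMF/H2O, 50 °C) then joins the CH2–B carbon to the (Z)-alkenyl iodide and comes back to the route at 20.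

Step 1. What may go wrong: the β-substituted cyclic enone may be too sluggish a dienophile, and the temperature needed may cause retro-[4+2] loss of CO2 from the adduct. The fallback sets out from 2: bromination and dehydrobromination (Br2, then Et3N, CH2Cl2, 0 °C) give the more dienophilic (R)-2-bromo-4-silyloxycyclopentenone F2. Its cycloaddition with 1 at lower temperature should give the tribromo bridged lactone F3. Bu3SnH/AIBN (2.2 equiv) then removes both tertiary α-carbonyl bromides (the ring fusion can only re-form cis), and the route is rejoined at 4.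

Step 5. What may go wrong: insertion of the hindered β-alkenyl acrylate into the alkenyl–rhodium bond may be slow, with competing protodeboronation, 1,6-addition or weak catalyst control. The fallback sets out from 5 and replaces catalyst control by auxiliary control. Heck coupling with (R)-3-acryloyl-4-benzyloxazolidin-2-one gives the N-enoyl oxazolidinone F4. Chelation-controlled conjugate addition of the isopropenyl cuprate (isopropenylmagnesium bromide, CuBr·SMe2, THF, −78 °C) anti to the benzyl group gives the imide adduct F5. Sm(OTf)3-catalysed methanolysis then releases the auxiliary and comes back to the route at 9.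

Further compounds
F1 | step 13 | boryl iodoalkenyl homoallylic alcohol (16 with CH2Bpin and (Z)-CH(OH)CH=CHI on the former diene carbon) | C=C(C)[C@H](CC(=O)OC)C1=C[C@H]2C(=O)O[C@@H]3C[C@](C)(O)[C@@H]([C@@H]32)[C@@]1(CB4OC(C)(C)C(C)(C)O4)[C@@H](O)/C=C\I
F2 | step 1 | (R)-2-bromo-4-(tert-butyldimethylsilyloxy)cyclopent-2-en-1-one | O=C1C(Br)=C[C@H](O[Si](C)(C)C(C)(C)C)C1
F3 | step 1 | tribromo bridged lactone (3 with bromine on the ring-fusion carbon alpha to the ketone) | BrC1=C[C@@]2(Br)C(=O)O[C@@H]1[C@@H]3[C@@]2(Br)C(=O)C[C@H]3O[Si](C)(C)C(C)(C)C
F4 | step 5 | N-enoyl oxazolidinone (5 with the 7-bromine replaced by the (E)-acryloyl (R)-4-benzyloxazolidinone) | O=C(/C=C/C1=C[C@H]2C(=O)O[C@@H]1[C@@H]3[C@H]2[C@H](O)C[C@H]3O[Si](C)(C)C(C)(C)C)N4[C@H](Cc5ccccc5)COC4=O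
F5 | step 5 | imide adduct (F4 after 1,4-addition of isopropenyl, S at the new centre) | C=C(C)[C@H](CC(=O)N4[C@H](Cc5ccccc5)COC4=O)C1=C[C@H]2C(=O)O[C@@H]1[C@@H]3[C@H]2[C@H](O)C[C@H]3O[Si](C)(C)C(C)(C)C
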